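The readings come from a simulation with constants of no real substance; the scatter is artificial.

Every unit of partner charged stays on the books: free, as second intermediate, in target, or, two to a unit, in homo product. I wrote that balance to decide what to do with the flask at 2.0 d.

| flask | substrate | partner | temperature | remark | time |
|---|---|---|---|---|---|
| delta | 0.050 M | 0.040 M | 35 °C | the very flask that is asked about, followed so far |  |
| gamma | 0.034 M | 0.040 M | 41 °C | run made earlier |  |
| flask | 0.050 M | 0.0400 M | 35 °C |  | 2.0 d |

- delta (time / h: target / %): 6.00: 36; 12.0: 53; 15.0: 57; 25.0: 60; 30.0: 63
- gamma (time / min: target / %): 8.00: 0; 15.0: 1; 30.0: 1; 60.0: 11; 120: 28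

(readings scatter by 1.5 percentage points)

- Sunday's: at 2.0 d add partner, 50.0% of the amount charged, then wait 25 h
- Tuesday's: at 2.0 d take out 90% of the target then present, then wait 25 h
- Monday's: change nothing and wait 25 h more
- Thursday's: at 2.0 d raise the temperature by 15 K, then wait 25 h

- removed target is counted in
- steps that have been proposed: substrate -> open intermediate; partner -> second intermediate; open intermediate + second intermediate -> target; 2 second intermediate -> homo product
- additions bring no volume worth counting

- target, in percent of the substrate first charged, at 2.0 d
- which option adds most target ("none" when 2 percentage points or less is all one gets) (Sunday's / Tuesday's / Monday's / Thursday's / none)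
- target present, with what was taken out counted in, in percent of the substrate first charged, after Sunday's
- target present, with what was taken out counted in, in percent of the substrate first charged, after Monday's

1. The flask held 0.0400 M of partner against 0.050 M of substrate, so partner was the limiting reagent. One partner goes into each target, so the balance capped target at 80.0% of the substrate.

2. The delta run read 60% at 25.0 h and 63% at 30.0 h. With a scatter of 1.5 percentage points on each reading, I took these as one level, 61.5%, and committed to that for the flask at 2.0 d.

3. That reading gave the coupling share, the target formed per partner charged: 76.9%. By the balance, I assigned the remainder of the partner to homo product.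

4. Waiting, removing target and heating put no partner into the flask, and the proposed steps show no way back from target. So I expected Monday's to stay at my level and chose Sunday's, which adds 0.0200 M of partner.

5. At the same coupling share, that addition gives 31 points, or 92.5% in all. But I put the uncoupled material at 38.5% of the substrate, less than at the start, and the proposed step to homo product also uses second intermediate. So I expected less than that sum.

The forecast gave 65% at 2.0 d, Sunday's as the best option, 86% after it and 65.5% after Monday's, holding that “waiting adds nothing and removing target does nothing”.

The flask gave 61.8% at 2.0 d. The best option was Sunday's, which added 24 points and reached 85.9%, while Monday's added 0.011 points and stayed at 61.8%.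

    substrate → open intermediate (k = 0.0190 min⁻¹, Ea = 96.0 kJ mol⁻¹)
    partner → second intermediate (k = 0.00330 min⁻¹, Ea = 88.0 kJ mol⁻¹)
    open intermediate + second intermediate → target (k = 0.390 M⁻¹ min⁻¹, Ea = 67.0 kJ mol⁻¹)
    2 second intermediate → homo product (k = 0.620 M⁻¹ min⁻¹, Ea = 73.0 kJ mol⁻¹)
    (constants at 35 °C)

Target in this flask stopped at 61.8% due to the falling level of partner: 0.00746% of its charge stood free at 48.0 h, and the run without that fall reached >99.9%. The coupling share came to 77.2% here, and to 60.3% on the partner added in Sunday's. The other case is a neighbour flask with the same charges but kept at 10 °C: its coupling share was 22.6%, yet partner still stood at 63.3% of its charge at 48.0 h.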